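The data stem from a simulated flask for substances that don't exist; the scatter is artificial.

In a one-step world the rate of making X follows c_L, so one percent more L gives one percent more rate and the apparent order in L is one. The runs below sag before they stop, so you need to reckon the correction to that one.

all flasks: L 10 mM
- grey: D 0.34 M; Q 0.60 M; run made earlier
- blue: D 0.75 M; Q 0.60 M; run made earlier
- flask: D 0.50 M; Q 0.600 M

| grey: time / s | grey: X / % | blue: time / s | blue: X / % |
|---|---|---|---|
| 10.0 | 8.6 | 10.0 | 5.2 |
| 15.0 | 13.4 | 15.0 | 7.8 |
| 25.0 | 21.4 | 25.0 | 12.1 |
| 40.0 | 30.9 | 40.0 | 18.0 |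
| 60.0 | 35.1 | 60.0 | 18.9 |
| 120 | 35.3 | 120 | 18.2 |

(scatter of a reading: 0.3 percentage points)

- the analysis behind the earlier runs scatters by 0.3 percentage points, standard deviation
- no earlier run changes the charge of L; that part of a forecast is a guess
- no earlier run changes the charge of Q; that part of a forecast is a guess

* apparent order in L when 20% of the D are converted (percent change of the rate of making X for one percent more L charged)
* apparent order in Q when 20% of the D are converted (percent change of the rate of making X for one percent more Q charged)

First, how fast does the rate sag? Compare the first 15.0 s with the window from 25.0 s to 40.0 s, whose middles lie 25.0 s apart. The grey run goes from 3.04 mM s⁻¹ to 2.15 mM s⁻¹, and the blue run from 3.90 mM s⁻¹ to 2.95 mM s⁻¹. The loss of rate per second, as a share of the late rate and taken over both runs, is 0.0144 s⁻¹; call it the sag. These are readings with their scatter, but the two runs lose 0.890 mM s⁻¹ and 0.950 mM s⁻¹, so I take the sag to run on the clock and use it for the flask, whose charge of D lies between theirs.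

Second, what does a clock do to the order? In the flask, 20% conversion means 0.100 M of X, an amount both runs pass inside the late window. One percent more L reaches it sooner by one percent of X over rate, and so meets a rate less sagged. The correction is therefore the sag times X over rate. With the flask's rate taken midway, 2.55 mM s⁻¹, that gives 0.563, so my order in L is 1.56. For Q I have no reckoning, since no run changes it.

The forecast gives 1 for L and 0.5 for Q, its ground for L being “A catalyst suggests order about 1”.

The flask gives 1.7 in L and 0.45 in Q.

    D + L → E (k = 2.86 M⁻¹ s⁻¹)
    Q + E → J (k = 17.4 M⁻¹ s⁻¹)
    J → L + X (k = 0.531 s⁻¹)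
    Q → Z (k = 0.0613 s⁻¹)

At 0.141 min the flask uses Q for Z 5.7 times faster than for J, and at 3.00 min Q, the limiting reagent, stands at 0% of its charge. Put the flask's own rate, 2.75 mM s⁻¹ at 0.470 min, in place of the midway one, and the correction is 0.524, an order in L of 1.52. For the blue run at the same 0.100 M of X, the sag of 0.0144 s⁻¹ with that run's late rate of 2.95 mM s⁻¹ reckons an order in L of 1.49.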